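**Strategy**

1. Ring labels: A is the 2-aryloxyphloroglucinol end, B and C are the inner rings, and D is the 3,4,5-trihydroxyphenoxy end. The retrosynthesis first cuts the eight benzylic O–C bonds (seven benzyl, one 4-methoxybenzyl = PMB).
2. Then, in rings A, B and C in turn, it cuts the C–C bond between the aryloxy-bearing carbon and one neighbouring C–OH carbon. That neighbour is rejoined as a lactone to the oxygen of the other C–OH carbon, so each benzene ring reverts to a 2-pyrone. The ArO–CH2 bond of each pyrone is cut last.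
3. Enabling feature: rings A, B and C are 1,2,3,5-tetraoxygenated benzenes. The carbon that carries the inter-ring oxygen lies between two C–OH carbons and para to the fourth oxygen. A 6-(aryloxymethyl)-4-alkoxy-2-pyrone gives exactly this pattern from its six carbons (CH2, C6, C5, C4, C3, C2) once C2–O1 breaks and CH2 bonds to C2.
4. Forward: ring D is bought as an arene and turned into a phenol. Rings C, B and A then arise in that order, each by SN2 etherification of the free isolated phenol with one bromomethylpyrone (made from triacetic acid lactone) followed by base-induced isomerisation. Between cycles the two new OH groups are benzylated and the PMB group is removed.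
5. No hindered, electron-rich diaryl ether bond is ever made at an arene carbon; each one starts as a plain ArO–CH2 ether.
6. Stereochemistry: the target and all isolated intermediates are achiral. The only geometric element is the cis placement of the carbon chain on the enol-ether double bond of the ring-opened intermediates, which comes from the pyrone ring.

Key step: step 6

Remark: C7 denotes the exocyclic carbon on pyrone C6. The anions are drawn in their carbanion resonance form, so the only double bond with defined geometry is the enol-ether bond of the ring-opened species. Its two carbon substituents are cis, which the CIP rules call E because the alkoxy oxygen outranks carbon.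

**Route**

Step 1
Reactants: 1 4-hydroxy-6-methyl-2H-pyran-2-one (triacetic acid lactone)
Product: 2 4-(4-methoxybenzyloxy)-6-methyl-2H-pyran-2-one
Conditions: 4-MeOC6H4CH2OH, PPh3, DIAD, THF, 0 °C to rt
Reagents that add atoms: 4-methoxybenzyl alcohol, COc1ccc(CO)cc1
Why: The acidic 4-OH of a 4-hydroxy-2-pyrone is a good Mitsunobu pronucleophile and should be alkylated on the 4-oxygen, avoiding the C3-alkylation seen with benzylic halides and base.

Step 2
Reactants: 2 4-(4-methoxybenzyloxy)-6-methyl-2H-pyran-2-one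
Product: 4 6-(hydroxymethyl)-4-(4-methoxybenzyloxy)-2H-pyran-2-one, via sodium C7 anion 3 (not isolated)
Conditions: NaN(SiMe3)2, THF, −78 °C; then 2-(phenylsulfonyl)-3-phenyloxaziridine, −78 °C; AcOH quench
Reagents that add atoms: 2-(phenylsulfonyl)-3-phenyloxaziridine (racemic), O=S(=O)(c1ccccc1)N1OC1c1ccccc1
Why: The amide base deprotonates reversibly and so settles on the more stable, fully conjugated anion at the 6-methyl group, which the N-sulfonyloxaziridine should hydroxylate at C7 (Davis oxidation), the site that restores the pyrone, while the sodium counter-ion limits addition to the sulfonimine and no radical step endangers the PMB benzylic position.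

Step 3
Reactants: 4 6-(hydroxymethyl)-4-(4-methoxybenzyloxy)-2H-pyran-2-one
Product: 5 6-(bromomethyl)-4-(4-methoxybenzyloxy)-2H-pyran-2-one
Conditions: CBr4, PPh3, CH2Cl2, 0 °C
Reagents that add atoms: carbon tetrabromide, BrC(Br)(Br)Br
Why: The Appel reaction converts a primary allylic-type alcohol into the bromide under neutral conditions that leave the lactone and the PMB enol ether untouched.

Step 4
Reactants: 6 3,4,5-tris(benzyloxy)benzaldehyde
Product: 8 3,4,5-tris(benzyloxy)phenol, via aryl formate 7 (not isolated)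
Conditions: mCPBA, CH2Cl2, 0 °C to rt, NaHCO3 wash; crude formate, K2CO3 (0.2 equiv), MeOH, rt
Reagents that add atoms: 3-chloroperoxybenzoic acid, O=C(OO)c1cccc(Cl)c1
Why: Electron-rich benzaldehydes undergo Baeyer–Villiger oxidation with aryl migration (Dakin-type outcome), and mild transesterification cleaves the aryl formate without touching the benzyl ethers.

Step 5
Reactants: 5 6-(bromomethyl)-4-(4-methoxybenzyloxy)-2H-pyran-2-one; 8 3,4,5-tris(benzyloxy)phenol
Product: 9 4-(4-methoxybenzyloxy)-6-{[3,4,5-tris(benzyloxy)phenoxy]methyl}-2H-pyran-2-one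
Conditions: K2CO3, acetone, rt
Reagents that add atoms: none
Why: In this Williamson ether synthesis the unhindered phenoxide should displace the activated primary bromide far faster than it can add to C4 or C6 of the pyrone, and carbonate is too weak to deprotonate the product.

Step 6
Reactants: 9 4-(4-methoxybenzyloxy)-6-{[3,4,5-tris(benzyloxy)phenoxy]methyl}-2H-pyran-2-one
Product: 12 5-(4-methoxybenzyloxy)-2-[3,4,5-tris(benzyloxy)phenoxy]benzene-1,3-diol, via potassium C7 anion 10 (not isolated), via dienylketene enolate 11 (not isolated)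
Conditions: KN(SiMe3)2 (2.5 equiv), THF (0.02 M), −78 to 50 °C, Ar; AcOH quench, degassed work-up
Reagents that add atoms: none
Why: Proposed new method: KN(SiMe3)2 removes a proton from the ArO–CH2 group to give the fully conjugated anion 10 (deprotonation at C3 is reversible and leads nowhere), and the lactone-enolate form of 10 expels the ring oxygen O1 as an enolate (E1cB), which breaks C2–O1 and gives the dienylketene enolate 11. The aryloxy-bearing carbon of 11 then bonds to the ketene carbon C2 and closes the six-membered carbocycle made of C7, C6, C5, C4, C3 and C2; the closure is a 6-(enolendo)-exo acylation at an sp carbon, equally read as the 6π electrocyclisation of a dienylketene, and the cyclohexadienone formed gives its doubly activated C–H proton to the second equivalent of base to end as the resorcinol dianion of ring C. The closest known reaction types are the base-induced Claisen cyclisation of 3,5-dioxohexanoates and triacetic lactone ethers to phloroglucinol derivatives and the closure of dienylketenes to phenols; neither has been shown for a 6-(aryloxymethyl)-4-alkoxy-2-pyrone. No stereocentre is formed, and the one geometric requirement, that C3 and C6 sit cis on the C4=C5 double bond of 11, is met because both were ring atoms of the pyrone. The selectivity needed is C- over O-acylation and intra- over intermolecular reaction: attack through oxygen only regenerates 10 and is reversible whereas C-attack is made irreversible by aromatisation, the aryloxy group stabilises charge on the attacking carbon, the hindered amide can neither exchange the C4 alkoxy group nor hydrolyse the lactone, and high dilution holds back condensation between two pyrones. The atom mapping fixes the substitution pattern, so the aryloxy carbon must end between the two new hydroxyls and para to the PMB ether.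

Step 7
Reactants: 12 5-(4-methoxybenzyloxy)-2-[3,4,5-tris(benzyloxy)phenoxy]benzene-1,3-diol
Product: 13 1,3-bis(benzyloxy)-5-(4-methoxybenzyloxy)-2-[3,4,5-tris(benzyloxy)phenoxy]benzene
Conditions: BnBr (2.5 equiv), K2CO3, DMF, rt, Ar
Reagents that add atoms: benzyl bromide, BrCc1ccccc1
Why: Williamson O-benzylation with carbonate in a dipolar aprotic solvent favours O- over C-alkylation of the electron-rich resorcinol and removes its air sensitivity.

Step 8
Reactants: 13 1,3-bis(benzyloxy)-5-(4-methoxybenzyloxy)-2-[3,4,5-tris(benzyloxy)phenoxy]benzene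
Product: 14 3,5-bis(benzyloxy)-4-[3,4,5-tris(benzyloxy)phenoxy]phenol
Conditions: TFA (5 vol %), 1,3,5-trimethoxybenzene (5 equiv), CH2Cl2, 0 °C
Reagents that add atoms: none
Why: Acidolysis of the PMB aryl ether runs through the stabilised 4-methoxybenzyl cation, plain benzyl ethers ionise far more slowly at this acidity and temperature, and the excess of a scavenger as nucleophilic as ring C takes up the cation by Friedel–Crafts alkylation before it can attack the substrate.

Step 9
Reactants: 5 6-(bromomethyl)-4-(4-methoxybenzyloxy)-2H-pyran-2-one; 14 3,5-bis(benzyloxy)-4-[3,4,5-tris(benzyloxy)phenoxy]phenol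
Product: 15 6-({3,5-bis(benzyloxy)-4-[3,4,5-tris(benzyloxy)phenoxy]phenoxy}methyl)-4-(4-methoxybenzyloxy)-2H-pyran-2-one
Conditions: K2CO3, acetone, rt
Reagents that add atoms: none
Why: This is the same Williamson ether synthesis as in step 5; the reacting OH of 14 has two ortho hydrogens and is as accessible as that of 8.

Step 10
Reactants: 15 6-({3,5-bis(benzyloxy)-4-[3,4,5-tris(benzyloxy)phenoxy]phenoxy}methyl)-4-(4-methoxybenzyloxy)-2H-pyran-2-one
Product: 18 2-{3,5-bis(benzyloxy)-4-[3,4,5-tris(benzyloxy)phenoxy]phenoxy}-5-(4-methoxybenzyloxy)benzene-1,3-diol, via potassium C7 anion 16 (not isolated), via dienylketene enolate 17 (not isolated)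
Conditions: KN(SiMe3)2 (2.5 equiv), THF (0.02 M), −78 to 50 °C, Ar; AcOH quench, degassed work-up
Reagents that add atoms: none
Why: Proposed new method: as in step 6, deprotonation at ArO–CH2 (16), E1cB loss of O1 to the dienylketene enolate 17, bonding of the aryloxy carbon to C2 (six-membered carbocycle, 6π or enolendo-exo closure) and aromatisation should build ring B, the closest known types again being the Claisen cyclisation of triketide esters and triacetic lactone ethers to phloroglucinols and the dienylketene-to-phenol closure, and the five benzyl ethers and the existing diaryl ether carry no proton that the amide base can remove.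

Step 11
Reactants: 18 2-{3,5-bis(benzyloxy)-4-[3,4,5-tris(benzyloxy)phenoxy]phenoxy}-5-(4-methoxybenzyloxy)benzene-1,3-diol
Product: 19 1,3-bis(benzyloxy)-2-{3,5-bis(benzyloxy)-4-[3,4,5-tris(benzyloxy)phenoxy]phenoxy}-5-(4-methoxybenzyloxy)benzene
Conditions: BnBr (2.5 equiv), K2CO3, DMF, rt, Ar
Reagents that add atoms: benzyl bromide, BrCc1ccccc1
Why: Williamson O-benzylation as in step 7, on the same 2-aryloxy-5-alkoxyresorcinol unit.

Step 12
Reactants: 19 1,3-bis(benzyloxy)-2-{3,5-bis(benzyloxy)-4-[3,4,5-tris(benzyloxy)phenoxy]phenoxy}-5-(4-methoxybenzyloxy)benzene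
Product: 20 3,5-bis(benzyloxy)-4-{3,5-bis(benzyloxy)-4-[3,4,5-tris(benzyloxy)phenoxy]phenoxy}phenol
Conditions: TFA (5 vol %), 1,3,5-trimethoxybenzene (5 equiv), CH2Cl2, 0 °C
Reagents that add atoms: none
Why: Selective acidolysis of the PMB aryl ether with a Friedel–Crafts cation scavenger as in step 8, with the seven benzyl ethers staying in place.

Step 13
Reactants: 5 6-(bromomethyl)-4-(4-methoxybenzyloxy)-2H-pyran-2-one; 20 3,5-bis(benzyloxy)-4-{3,5-bis(benzyloxy)-4-[3,4,5-tris(benzyloxy)phenoxy]phenoxy}phenol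
Product: 21 6-[(3,5-bis(benzyloxy)-4-{3,5-bis(benzyloxy)-4-[3,4,5-tris(benzyloxy)phenoxy]phenoxy}phenoxy)methyl]-4-(4-methoxybenzyloxy)-2H-pyran-2-one
Conditions: K2CO3, acetone–DMF, rt
Reagents that add atoms: none
Why: Williamson ether synthesis as in steps 5 and 9, with DMF added only to keep the larger phenoxide in solution.

Step 14
Reactants: 21 6-[(3,5-bis(benzyloxy)-4-{3,5-bis(benzyloxy)-4-[3,4,5-tris(benzyloxy)phenoxy]phenoxy}phenoxy)methyl]-4-(4-methoxybenzyloxy)-2H-pyran-2-one
Product: 24 2-(3,5-bis(benzyloxy)-4-{3,5-bis(benzyloxy)-4-[3,4,5-tris(benzyloxy)phenoxy]phenoxy}phenoxy)-5-(4-methoxybenzyloxy)benzene-1,3-diol, via potassium C7 anion 22 (not isolated), via dienylketene enolate 23 (not isolated)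
Conditions: KN(SiMe3)2 (2.5 equiv), THF (0.02 M), −78 to 50 °C, Ar; AcOH quench, degassed work-up
Reagents that add atoms: none
Why: Proposed new method: the sequence of step 6 (C7 anion 22, E1cB opening to the dienylketene enolate 23, C7–C2 bond formation closing a six-membered carbocycle, aromatisation to the dianion) should build ring A, with the Claisen cyclisation of triketide esters and triacetic lactone ethers to phloroglucinols and the dienylketene-to-phenol closure as the closest known types, and the reacting pyrone unit is the same as before because the growing chain sits one ether oxygen away from it.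

Step 15
Reactants: 24 2-(3,5-bis(benzyloxy)-4-{3,5-bis(benzyloxy)-4-[3,4,5-tris(benzyloxy)phenoxy]phenoxy}phenoxy)-5-(4-methoxybenzyloxy)benzene-1,3-diol
Product: 25 2-{4-[4-(3,4,5-trihydroxyphenoxy)-3,5-dihydroxyphenoxy]-3,5-dihydroxyphenoxy}benzene-1,3,5-triol (CNP0333502.0)
Conditions: H2 (1 atm), Pd(OH)2 on carbon, degassed THF–MeOH, rt; filtration and concentration under Ar
Reagents that add atoms: none
Why: Catalytic hydrogenolysis should cleave the seven benzyl ethers and the PMB ether in one operation, while the diaryl ether bonds and the arene rings are inert to palladium at atmospheric pressure.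

**Compound list**

1 | 4-hydroxy-6-methyl-2H-pyran-2-one (triacetic acid lactone) | Cc1cc(O)cc(=O)o1 | starting material
2 | 4-(4-methoxybenzyloxy)-6-methyl-2H-pyran-2-one | COc1ccc(COc2cc(C)oc(=O)c2)cc1 | intermediate
3 | sodium salt of 2 deprotonated at the 6-methyl carbon (C7) | [Na+].COc1ccc(COc2cc([CH2-])oc(=O)c2)cc1 | intermediate (not isolated)
4 | 6-(hydroxymethyl)-4-(4-methoxybenzyloxy)-2H-pyran-2-one | COc1ccc(COc2cc(CO)oc(=O)c2)cc1 | intermediate
5 | 6-(bromomethyl)-4-(4-methoxybenzyloxy)-2H-pyran-2-one | COc1ccc(COc2cc(CBr)oc(=O)c2)cc1 | intermediate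
6 | 3,4,5-tris(benzyloxy)benzaldehyde | O=Cc1cc(OCc2ccccc2)c(OCc2ccccc2)c(OCc2ccccc2)c1 | starting material
7 | 3,4,5-tris(benzyloxy)phenyl formate | O=COc1cc(OCc2ccccc2)c(OCc2ccccc2)c(OCc2ccccc2)c1 | intermediate (not isolated)
8 | 3,4,5-tris(benzyloxy)phenol | Oc1cc(OCc2ccccc2)c(OCc2ccccc2)c(OCc2ccccc2)c1 | intermediate
9 | 4-(4-methoxybenzyloxy)-6-{[3,4,5-tris(benzyloxy)phenoxy]methyl}-2H-pyran-2-one | COc1ccc(COc2cc(COc3cc(OCc4ccccc4)c(OCc4ccccc4)c(OCc4ccccc4)c3)oc(=O)c2)cc1 | intermediate
10 | potassium salt of 9 deprotonated at C7 | [K+].COc1ccc(COc2cc([CH-]Oc3cc(OCc4ccccc4)c(OCc4ccccc4)c(OCc4ccccc4)c3)oc(=O)c2)cc1 | intermediate (not isolated)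
11 | potassium enolate of (3E)-3-(4-methoxybenzyloxy)-6-[3,4,5-tris(benzyloxy)phenoxy]hexa-1,3-diene-1,5-dione (ring-opened dienylketene) | [K+].COc1ccc(COC(/C=C=O)=C/C(=O)[CH-]Oc2cc(OCc3ccccc3)c(OCc3ccccc3)c(OCc3ccccc3)c2)cc1 | intermediate (not isolated)
12 | 5-(4-methoxybenzyloxy)-2-[3,4,5-tris(benzyloxy)phenoxy]benzene-1,3-diol | COc1ccc(COc2cc(O)c(Oc3cc(OCc4ccccc4)c(OCc4ccccc4)c(OCc4ccccc4)c3)c(O)c2)cc1 | intermediate
13 | 1,3-bis(benzyloxy)-5-(4-methoxybenzyloxy)-2-[3,4,5-tris(benzyloxy)phenoxy]benzene | COc1ccc(COc2cc(OCc3ccccc3)c(Oc3cc(OCc4ccccc4)c(OCc4ccccc4)c(OCc4ccccc4)c3)c(OCc3ccccc3)c2)cc1 | intermediate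
14 | 3,5-bis(benzyloxy)-4-[3,4,5-tris(benzyloxy)phenoxy]phenol | Oc1cc(OCc2ccccc2)c(Oc2cc(OCc3ccccc3)c(OCc3ccccc3)c(OCc3ccccc3)c2)c(OCc2ccccc2)c1 | intermediate
15 | 6-({3,5-bis(benzyloxy)-4-[3,4,5-tris(benzyloxy)phenoxy]phenoxy}methyl)-4-(4-methoxybenzyloxy)-2H-pyran-2-one | COc1ccc(COc2cc(COc3cc(OCc4ccccc4)c(Oc4cc(OCc5ccccc5)c(OCc5ccccc5)c(OCc5ccccc5)c4)c(OCc4ccccc4)c3)oc(=O)c2)cc1 | intermediate
16 | potassium salt of 15 deprotonated at C7 | [K+].COc1ccc(COc2cc([CH-]Oc3cc(OCc4ccccc4)c(Oc4cc(OCc5ccccc5)c(OCc5ccccc5)c(OCc5ccccc5)c4)c(OCc4ccccc4)c3)oc(=O)c2)cc1 | intermediate (not isolated)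
17 | potassium enolate of (3E)-6-{3,5-bis(benzyloxy)-4-[3,4,5-tris(benzyloxy)phenoxy]phenoxy}-3-(4-methoxybenzyloxy)hexa-1,3-diene-1,5-dione | [K+].COc1ccc(COC(/C=C=O)=C/C(=O)[CH-]Oc2cc(OCc3ccccc3)c(Oc3cc(OCc4ccccc4)c(OCc4ccccc4)c(OCc4ccccc4)c3)c(OCc3ccccc3)c2)cc1 | intermediate (not isolated)
18 | 2-{3,5-bis(benzyloxy)-4-[3,4,5-tris(benzyloxy)phenoxy]phenoxy}-5-(4-methoxybenzyloxy)benzene-1,3-diol | COc1ccc(COc2cc(O)c(Oc3cc(OCc4ccccc4)c(Oc4cc(OCc5ccccc5)c(OCc5ccccc5)c(OCc5ccccc5)c4)c(OCc4ccccc4)c3)c(O)c2)cc1 | intermediate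
19 | 1,3-bis(benzyloxy)-2-{3,5-bis(benzyloxy)-4-[3,4,5-tris(benzyloxy)phenoxy]phenoxy}-5-(4-methoxybenzyloxy)benzene | COc1ccc(COc2cc(OCc3ccccc3)c(Oc3cc(OCc4ccccc4)c(Oc4cc(OCc5ccccc5)c(OCc5ccccc5)c(OCc5ccccc5)c4)c(OCc4ccccc4)c3)c(OCc3ccccc3)c2)cc1 | intermediate
20 | 3,5-bis(benzyloxy)-4-{3,5-bis(benzyloxy)-4-[3,4,5-tris(benzyloxy)phenoxy]phenoxy}phenol | Oc1cc(OCc2ccccc2)c(Oc2cc(OCc3ccccc3)c(Oc3cc(OCc4ccccc4)c(OCc4ccccc4)c(OCc4ccccc4)c3)c(OCc3ccccc3)c2)c(OCc2ccccc2)c1 | intermediate
21 | 6-[(3,5-bis(benzyloxy)-4-{3,5-bis(benzyloxy)-4-[3,4,5-tris(benzyloxy)phenoxy]phenoxy}phenoxy)methyl]-4-(4-methoxybenzyloxy)-2H-pyran-2-one | COc1ccc(COc2cc(COc3cc(OCc4ccccc4)c(Oc4cc(OCc5ccccc5)c(Oc5cc(OCc6ccccc6)c(OCc6ccccc6)c(OCc6ccccc6)c5)c(OCc5ccccc5)c4)c(OCc4ccccc4)c3)oc(=O)c2)cc1 | intermediate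
22 | potassium salt of 21 deprotonated at C7 | [K+].COc1ccc(COc2cc([CH-]Oc3cc(OCc4ccccc4)c(Oc4cc(OCc5ccccc5)c(Oc5cc(OCc6ccccc6)c(OCc6ccccc6)c(OCc6ccccc6)c5)c(OCc5ccccc5)c4)c(OCc4ccccc4)c3)oc(=O)c2)cc1 | intermediate (not isolated)
23 | potassium enolate of (3E)-6-(3,5-bis(benzyloxy)-4-{3,5-bis(benzyloxy)-4-[3,4,5-tris(benzyloxy)phenoxy]phenoxy}phenoxy)-3-(4-methoxybenzyloxy)hexa-1,3-diene-1,5-dione | [K+].COc1ccc(COC(/C=C=O)=C/C(=O)[CH-]Oc2cc(OCc3ccccc3)c(Oc3cc(OCc4ccccc4)c(Oc4cc(OCc5ccccc5)c(OCc5ccccc5)c(OCc5ccccc5)c4)c(OCc4ccccc4)c3)c(OCc3ccccc3)c2)cc1 | intermediate (not isolated)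
24 | 2-(3,5-bis(benzyloxy)-4-{3,5-bis(benzyloxy)-4-[3,4,5-tris(benzyloxy)phenoxy]phenoxy}phenoxy)-5-(4-methoxybenzyloxy)benzene-1,3-diol | COc1ccc(COc2cc(O)c(Oc3cc(OCc4ccccc4)c(Oc4cc(OCc5ccccc5)c(Oc5cc(OCc6ccccc6)c(OCc6ccccc6)c(OCc6ccccc6)c5)c(OCc5ccccc5)c4)c(OCc4ccccc4)c3)c(O)c2)cc1 | intermediate
25 | 2-{4-[4-(3,4,5-trihydroxyphenoxy)-3,5-dihydroxyphenoxy]-3,5-dihydroxyphenoxy}benzene-1,3,5-triol (CNP0333502.0, achiral) | Oc1cc(O)c(Oc2cc(O)c(Oc3cc(O)c(Oc4cc(O)c(O)c(O)c4)c(O)c3)c(O)c2)c(O)c1 | target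

**Step count**

Total steps: 15.
Longest linear sequence: 14 steps (steps 1–3 and 5–15, from triacetic acid lactone 1). The branch from aldehyde 6 has 12 steps.

**Steps most likely to fail**

Step 6 (ring C).
- What may go wrong: expulsion of the ring oxygen from the delocalised anion may be too slow, so the anion is used up by condensation with pyrone that has not yet reacted. Alternatively, the opened species may only reclose through oxygen.
- The fallback makes the hindered ether by a copper-catalysed Ullmann coupling on a bromide activated by a para formyl group. A Dakin-type oxidation then turns that formyl group into the missing oxygen. It sets out from phenol 8 and comes back at phenol 14, bypassing steps 5 to 8.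
- Commercial 4-bromo-3,5-dimethoxybenzaldehyde is demethylated with BBr3 in CH2Cl2 to 4-bromo-3,5-dihydroxybenzaldehyde F1. This is benzylated (BnBr, K2CO3, DMF) to 3,5-bis(benzyloxy)-4-bromobenzaldehyde F2.
- Coupling of 8 with F2 (CuI, N,N-dimethylglycine, Cs2CO3, dioxane, 100 °C) should give 3,5-bis(benzyloxy)-4-[3,4,5-tris(benzyloxy)phenoxy]benzaldehyde F3.
- mCPBA in CH2Cl2 converts F3 into 3,5-bis(benzyloxy)-4-[3,4,5-tris(benzyloxy)phenoxy]phenyl formate F4, and methanolysis (K2CO3, MeOH) releases 14.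

Step 10 (ring B).
- What may go wrong: the bulkier aryloxy group may slow the closure, so longer heating is needed. During that time the ketene can be intercepted intermolecularly, or aryloxide can be lost from the side chain.
- The fallback sets out from phenol 14 and comes back at phenol 20, bypassing steps 9 to 12.
- Phenol 14 is coupled with 3,5-bis(benzyloxy)-4-bromobenzaldehyde F2, made as described for step 6, under the same Ullmann conditions (CuI, N,N-dimethylglycine, Cs2CO3, dioxane, 100 °C). This should give 3,5-bis(benzyloxy)-4-{3,5-bis(benzyloxy)-4-[3,4,5-tris(benzyloxy)phenoxy]phenoxy}benzaldehyde F5.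
- Baeyer–Villiger oxidation with mCPBA gives 3,5-bis(benzyloxy)-4-{3,5-bis(benzyloxy)-4-[3,4,5-tris(benzyloxy)phenoxy]phenoxy}phenyl formate F6, and methanolysis gives 20.

Step 14 (ring A).
- What may go wrong: the potassium salts of the large substrate may be poorly soluble and close slowly, and the electron-rich dianion may oxidise during work-up.
- The fallback sets out from phenol 20 and comes back at the target 25, bypassing steps 13 to 15.
- Ullmann coupling of 20 with 3,5-bis(benzyloxy)-4-bromobenzaldehyde F2 should give 3,5-bis(benzyloxy)-4-(3,5-bis(benzyloxy)-4-{3,5-bis(benzyloxy)-4-[3,4,5-tris(benzyloxy)phenoxy]phenoxy}phenoxy)benzaldehyde F7.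
- mCPBA gives the corresponding tetra-aryl formate F8, and methanolysis gives 3,5-bis(benzyloxy)-4-(3,5-bis(benzyloxy)-4-{3,5-bis(benzyloxy)-4-[3,4,5-tris(benzyloxy)phenoxy]phenoxy}phenoxy)phenol F9.
- Hydrogenolysis of the nine benzyl ethers of F9 (H2, Pd(OH)2 on carbon, degassed THF–MeOH) gives 25.

**Further compounds**

F1 | step 6 | 4-bromo-3,5-dihydroxybenzaldehyde | O=Cc1cc(O)c(Br)c(O)c1
F2 | step 6 | 3,5-bis(benzyloxy)-4-bromobenzaldehyde | O=Cc1cc(OCc2ccccc2)c(Br)c(OCc2ccccc2)c1
F3 | step 6 | 3,5-bis(benzyloxy)-4-[3,4,5-tris(benzyloxy)phenoxy]benzaldehyde | O=Cc1cc(OCc2ccccc2)c(Oc2cc(OCc3ccccc3)c(OCc3ccccc3)c(OCc3ccccc3)c2)c(OCc2ccccc2)c1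
F4 | step 6 | 3,5-bis(benzyloxy)-4-[3,4,5-tris(benzyloxy)phenoxy]phenyl formate | O=COc1cc(OCc2ccccc2)c(Oc2cc(OCc3ccccc3)c(OCc3ccccc3)c(OCc3ccccc3)c2)c(OCc2ccccc2)c1
F5 | step 10 | 3,5-bis(benzyloxy)-4-{3,5-bis(benzyloxy)-4-[3,4,5-tris(benzyloxy)phenoxy]phenoxy}benzaldehyde | O=Cc1cc(OCc2ccccc2)c(Oc2cc(OCc3ccccc3)c(Oc3cc(OCc4ccccc4)c(OCc4ccccc4)c(OCc4ccccc4)c3)c(OCc3ccccc3)c2)c(OCc2ccccc2)c1
F6 | step 10 | 3,5-bis(benzyloxy)-4-{3,5-bis(benzyloxy)-4-[3,4,5-tris(benzyloxy)phenoxy]phenoxy}phenyl formate | O=COc1cc(OCc2ccccc2)c(Oc2cc(OCc3ccccc3)c(Oc3cc(OCc4ccccc4)c(OCc4ccccc4)c(OCc4ccccc4)c3)c(OCc3ccccc3)c2)c(OCc2ccccc2)c1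
F7 | step 14 | 3,5-bis(benzyloxy)-4-(3,5-bis(benzyloxy)-4-{3,5-bis(benzyloxy)-4-[3,4,5-tris(benzyloxy)phenoxy]phenoxy}phenoxy)benzaldehyde | O=Cc1cc(OCc2ccccc2)c(Oc2cc(OCc3ccccc3)c(Oc3cc(OCc4ccccc4)c(Oc4cc(OCc5ccccc5)c(OCc5ccccc5)c(OCc5ccccc5)c4)c(OCc4ccccc4)c3)c(OCc3ccccc3)c2)c(OCc2ccccc2)c1
F8 | step 14 | 3,5-bis(benzyloxy)-4-(3,5-bis(benzyloxy)-4-{3,5-bis(benzyloxy)-4-[3,4,5-tris(benzyloxy)phenoxy]phenoxy}phenoxy)phenyl formate | O=COc1cc(OCc2ccccc2)c(Oc2cc(OCc3ccccc3)c(Oc3cc(OCc4ccccc4)c(Oc4cc(OCc5ccccc5)c(OCc5ccccc5)c(OCc5ccccc5)c4)c(OCc4ccccc4)c3)c(OCc3ccccc3)c2)c(OCc2ccccc2)c1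
F9 | step 14 | 3,5-bis(benzyloxy)-4-(3,5-bis(benzyloxy)-4-{3,5-bis(benzyloxy)-4-[3,4,5-tris(benzyloxy)phenoxy]phenoxy}phenoxy)phenol | Oc1cc(OCc2ccccc2)c(Oc2cc(OCc3ccccc3)c(Oc3cc(OCc4ccccc4)c(Oc4cc(OCc5ccccc5)c(OCc5ccccc5)c(OCc5ccccc5)c4)c(OCc4ccccc4)c3)c(OCc3ccccc3)c2)c(OCc2ccccc2)c1
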